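**Assumption:** the target, 1-(2,4-dihydroxy-3-methoxyphenyl)-7-(4-methoxyphenyl)heptan-3-one, has no stereocentre and no stereogenic double bond, so it is achiral and needs no stereocontrol.

**Retrosynthetic overview**
1. Target ⇒ the bis-O-benzyl ketone (final hydrogenolysis of the two phenol protecting groups).
2. Key disconnection: the aryl–CH2 bond. The β-carbon of the heptan-3-one acts as a nucleophile (ketone homoenolate, released from a 1-substituted cyclopropanol) and is arylated by an aryl bromide under Pd catalysis.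
3. Cyclopropanol ⇒ Kulinkovich reaction of methyl 5-(4-methoxyphenyl)pentanoate ⇐ the commercial acid.
4. Aryl bromide ⇒ para-selective bromination of dibenzylated 2-methoxyresorcinol.
5. Rings: both benzene rings are bought. The only ring built is the cyclopropane (step 2), and it is opened again in the key step (step 5).

**Route**

Step 1
Reactants: 1 5-(4-methoxyphenyl)pentanoic acid
Product: 2 methyl 5-(4-methoxyphenyl)pentanoate
Conditions: MeOH, cat. H2SO4, reflux
Reagents that add atoms: methanol, CO
Why: Fischer esterification, driven by excess methanol, gives the ester needed for the Kulinkovich reaction.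

Step 2
Reactants: 2 methyl 5-(4-methoxyphenyl)pentanoate
Product: 3 1-[4-(4-methoxyphenyl)butyl]cyclopropan-1-ol
Conditions: EtMgBr (2.5 equiv, slow addition), Ti(OiPr)4 (0.2 equiv), THF, 0 °C to rt; aqueous work-up
Reagents that add atoms: ethylmagnesium bromide, CC[Mg]Br
Why: Kulinkovich cyclopropanation, in which the titanacyclopropane formed from EtMgBr and Ti(OiPr)4 adds twice to the ester carbonyl as a 1,2-dicarbanion equivalent and so stores the ketone homoenolate as a strained cyclopropanol.

Step 3
Reactants: 4 2-methoxybenzene-1,3-diol (2-methoxyresorcinol)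
Product: 5 1,3-bis(benzyloxy)-2-methoxybenzene
Conditions: BnBr (2.3 equiv), K2CO3, DMF, 60 °C
Reagents that add atoms: benzyl bromide, BrCc1ccccc1
Why: Williamson ether synthesis masks both phenols so they interfere with neither the bromination nor the basic Pd coupling.

Step 4
Reactants: 5 1,3-bis(benzyloxy)-2-methoxybenzene
Product: 6 1,3-bis(benzyloxy)-4-bromo-2-methoxybenzene
Conditions: NBS (1.0 equiv), MeCN, 0 °C to rt, dark
Reagents that add atoms: N-bromosuccinimide, O=C1CCC(=O)N1Br
Why: electrophilic aromatic bromination goes to C4 (para to one OBn, ortho to the other) because the central OMe is twisted out of conjugation and does not activate C5, as in the known 4-bromination of 1,2,3-trialkoxybenzenes.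

Step 5
Reactants: 3 1-[4-(4-methoxyphenyl)butyl]cyclopropan-1-ol (1.3 equiv); 6 1,3-bis(benzyloxy)-4-bromo-2-methoxybenzene
Product: 8 1-[2,4-bis(benzyloxy)-3-methoxyphenyl]-7-(4-methoxyphenyl)heptan-3-one, via palladium homoenolate 7 (not isolated)
Conditions: Pd(OAc)2 (5 mol %), XPhos (10 mol %), Cs2CO3 (2 equiv), toluene, 80 °C, Ar
Reagents that add atoms: none
Why: Pd-catalysed ring-opening cross-coupling of a cyclopropanol (ketone homoenolate arylation), in which oxidative addition of 6, alkoxide exchange and strain-driven β-carbon elimination give the β-palladated ketone 7, and the bulky biarylphosphine makes C(sp2)–C(sp3) reductive elimination faster than β-hydride elimination; no stereocentre is formed.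

Step 6
Reactants: 8 1-[2,4-bis(benzyloxy)-3-methoxyphenyl]-7-(4-methoxyphenyl)heptan-3-one
Product: 9 1-(2,4-dihydroxy-3-methoxyphenyl)-7-(4-methoxyphenyl)heptan-3-one (target)
Conditions: H2 (1 atm), 10% Pd/C, EtOAc, rt
Reagents that add atoms: none
Why: catalytic hydrogenolysis cleaves both aryl benzyl ethers under neutral conditions that leave the dialkyl ketone and the two aryl methyl ethers untouched.

**Compound list**
1 | 5-(4-methoxyphenyl)pentanoic acid | COc1ccc(CCCCC(=O)O)cc1 | starting material
2 | methyl 5-(4-methoxyphenyl)pentanoate | COc1ccc(CCCCC(=O)OC)cc1 | intermediate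
3 | 1-[4-(4-methoxyphenyl)butyl]cyclopropan-1-ol | COc1ccc(CCCCC2(O)CC2)cc1 | intermediate
4 | 2-methoxybenzene-1,3-diol (2-methoxyresorcinol) | COc1c(O)cccc1O | starting material
5 | 1,3-bis(benzyloxy)-2-methoxybenzene | COc1c(OCc2ccccc2)cccc1OCc1ccccc1 | intermediate
6 | 1,3-bis(benzyloxy)-4-bromo-2-methoxybenzene | COc1c(OCc2ccccc2)ccc(Br)c1OCc1ccccc1 | intermediate
7 | [2,4-bis(benzyloxy)-3-methoxyphenyl][7-(4-methoxyphenyl)-3-oxoheptyl]palladium(II), the palladium homoenolate (XPhos ligand not drawn) | COc1ccc(CCCCC(=O)CC[Pd]c2ccc(OCc3ccccc3)c(OC)c2OCc2ccccc2)cc1 | intermediate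
8 | 1-[2,4-bis(benzyloxy)-3-methoxyphenyl]-7-(4-methoxyphenyl)heptan-3-one | COc1ccc(CCCCC(=O)CCc2ccc(OCc3ccccc3)c(OC)c2OCc2ccccc2)cc1 | intermediate
9 | 1-(2,4-dihydroxy-3-methoxyphenyl)-7-(4-methoxyphenyl)heptan-3-one | COc1ccc(CCCCC(=O)CCc2ccc(O)c(OC)c2O)cc1 | target

**Step count**
Total steps: 6. Longest linear sequence: 4 (1 → 2 → 3 → 8 → 9, or 4 → 5 → 6 → 8 → 9).

**Three steps most likely to fail, with fallbacks**

Step 5 (homoenolate arylation). The risks are β-hydride elimination of the palladium homoenolate to the vinyl ketone and slow oxidative addition of the electron-rich, ortho-substituted bromide. The fallback sets out from 3 (and uses 6) and comes back at 8. It makes the elimination deliberate: Pd(OAc)2 (cat.), pyridine, O2, toluene, 80 °C opens 3 oxidatively to the vinyl ketone 7-(4-methoxyphenyl)hept-1-en-3-one F1. Copper-catalysed conjugate borylation (CuCl, NaOtBu, DPEphos, B2pin2, MeOH, THF, rt) then turns the β-carbon back into a nucleophile as 7-(4-methoxyphenyl)-1-(4,4,5,5-tetramethyl-1,3,2-dioxaborolan-2-yl)heptan-3-one F2. Aqueous KHF2 in MeOH converts this into the bench-stable boron homoenolate potassium trifluoro[7-(4-methoxyphenyl)-3-oxoheptyl]borate F3. Suzuki–Miyaura coupling of F3 with 6 (Pd(OAc)2, RuPhos, K2CO3, toluene/H2O, 85 °C) gives 8, and step 6 follows unchanged.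

Step 2 (Kulinkovich). The risks are incomplete conversion or over-addition of the Grignard reagent to give the tertiary alcohol. The fallback sets out from 1 and comes back at 3, building the cyclopropanol by cyclopropanating an enol ether instead. MeLi (2.2 equiv), THF, 0 °C converts the acid into the methyl ketone 6-(4-methoxyphenyl)hexan-2-one F4. Kinetic enolisation (LDA, THF, −78 °C, then TMSCl) gives the terminal silyl enol ether {[6-(4-methoxyphenyl)hex-1-en-2-yl]oxy}trimethylsilane F5. Furukawa–Simmons–Smith cyclopropanation (Et2Zn, CH2I2, CH2Cl2, 0 °C) gives {1-[4-(4-methoxyphenyl)butyl]cyclopropoxy}trimethylsilane F6, and neutral methanolysis (MeOH, rt) releases 3.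

Step 6 (hydrogenolysis). The risks are incomplete cleavage of the hindered 2-OBn and reductive loss of the ketone through the ortho-phenol hemiketal/chromene, which would give a chroman. The fallback sets out from 4 and comes back at 9, replacing the hydrogenolysable groups with acid-labile ones. MOMCl, iPr2NEt, CH2Cl2 gives 2-methoxy-1,3-bis(methoxymethoxy)benzene F7. NBS, MeCN, 0 °C gives 1-bromo-3-methoxy-2,4-bis(methoxymethoxy)benzene F8. The same Pd(OAc)2/XPhos/Cs2CO3 coupling with 3 gives 1-[3-methoxy-2,4-bis(methoxymethoxy)phenyl]-7-(4-methoxyphenyl)heptan-3-one F9. Aqueous 3 M HCl in THF at 40 °C then removes both MOM groups to give 9; in water any hemiketal or enol ether formed reverts to the open keto-phenol.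

**Further compounds**
F1 | step 5 | 7-(4-methoxyphenyl)hept-1-en-3-one | COc1ccc(CCCCC(=O)C=C)cc1
F2 | step 5 | 7-(4-methoxyphenyl)-1-(4,4,5,5-tetramethyl-1,3,2-dioxaborolan-2-yl)heptan-3-one | COc1ccc(CCCCC(=O)CCB2OC(C)(C)C(C)(C)O2)cc1
F3 | step 5 | potassium trifluoro[7-(4-methoxyphenyl)-3-oxoheptyl]borate | COc1ccc(CCCCC(=O)CC[B-](F)(F)F)cc1.[K+]
F4 | step 2 | 6-(4-methoxyphenyl)hexan-2-one | COc1ccc(CCCCC(C)=O)cc1
F5 | step 2 | {[6-(4-methoxyphenyl)hex-1-en-2-yl]oxy}trimethylsilane | COc1ccc(CCCCC(=C)O[Si](C)(C)C)cc1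
F6 | step 2 | {1-[4-(4-methoxyphenyl)butyl]cyclopropoxy}trimethylsilane | COc1ccc(CCCCC2(O[Si](C)(C)C)CC2)cc1
F7 | step 6 | 2-methoxy-1,3-bis(methoxymethoxy)benzene | COCOc1cccc(OCOC)c1OC
F8 | step 6 | 1-bromo-3-methoxy-2,4-bis(methoxymethoxy)benzene | COCOc1ccc(Br)c(OCOC)c1OC
F9 | step 6 | 1-[3-methoxy-2,4-bis(methoxymethoxy)phenyl]-7-(4-methoxyphenyl)heptan-3-one | COCOc1ccc(CCC(=O)CCCCc2ccc(OC)cc2)c(OCOC)c1OC
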